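**A direct plan would** take three ready-made phloroglucinol rings and join them through two methylene bridges. The central (2R)-2-methylbutanoylphloroglucinol A1 would be alkylated by o-quinone methides released from the Mannich bases A2 (acetyl ring) and A3 (isobutyryl ring), the first coupling giving the mono-bridged dimer A4. Its weakest steps would be these:
- The preparation of A1 by auxiliary-controlled enolate methylation, auxiliary cleavage, amide formation and aryllithium acylation of a tribenzylated ring would spend about seven steps on one small stereocentre, with the facial selectivity of one methylation as its only control.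
- The partial benzylation meant to leave only the hydroxyl between C-methyl and acyl group free for O-methylation would rest on a weak steric preference between two chelated hydroxyls, and would cost three protecting-group steps on each outer ring.
- The first quinone methide coupling would need a large excess of the precious chiral A1 to hold back double alkylation, hot and beside an amine, where bridge scrambling and erosion of the α-stereocentre could not be excluded.

**Plan of the new route.** The central ring B is made last. The retrosynthesis first cuts both ring bonds at its acyl-bearing carbon C1 (C1–C2 and C1–C6). That leaves the silyl enol ether of (R)-3-methylpentan-2-one and a 3-oxoglutaric unit (C2–C6) whose two carboxyl carbons are stored as aryl lactones on the phenols of the outer rings A (acetyl) and C (isobutyryl). The two C(ring B)–CH2 bonds are then cut as Knoevenagel C=C bonds between dimethyl 3-oxopentanedioate and two aldehydes, and last the acyl and formyl groups of these. Rings arise in the order A/C (one bought phloroglucinol), the two lactone rings, then ring B in the key step. The enabling feature is that ring B is the enol form of a 2-acylcyclohexane-1,3,5-trione with C3 and C5 exchanged by the local axis through C1 and C4, and each bridge CH2 is ortho to a phenolic OH of ring A or C. The formyl carbon (the future bridge) is para to the hydroxyl to be methylated and directs that step, so no auxiliary, benzyl ether, quinone methide or excess of a chiral monomer occurs.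

Key step: step 10

Remark: (R)-2-methylbutanoic acid is taken as a commercial single enantiomer, and each lactone is drawn closed onto the hydroxyl next to the ring methyl group (the one not chelated by the ring ketone); the regioisomeric lactones would converge in step 10.

Step 1
Reactants: 1 2-methylbenzene-1,3,5-triol
Product: 3 2,4,6-trihydroxy-3-methylbenzaldehyde, via iminium chloride 2 (not isolated)
Conditions: POCl3 (1.1 eq), DMF (1.3 eq), EtOAc, 0 °C to rt; H2O, 60 °C
Reagents that add atoms: N,N-dimethylformamide, CN(C)C=O; water, O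
Why: Vilsmeier–Haack formylation, in which the chloroiminium ion attacks one of the two equivalent free ring carbons and the iminium salt 2 deactivates the ring against a second formylation before hydrolysis gives the aldehyde.

Step 2
Reactants: 3 2,4,6-trihydroxy-3-methylbenzaldehyde
Product: 4 2,6-dihydroxy-4-methoxy-3-methylbenzaldehyde
Conditions: MeI (1.05 eq), Li2CO3 (1.1 eq), DMF, 40 °C
Reagents that add atoms: iodomethane, CI
Why: Williamson O-methylation under a weak base should select the 4-OH, which is para to the formyl group, the most acidic and the only hydroxyl not hydrogen-bonded to the carbonyl; the directing formyl carbon is the future methylene bridge.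

Step 3
Reactants: 4 2,6-dihydroxy-4-methoxy-3-methylbenzaldehyde; 5 acetyl chloride
Product: 6 3-acetyl-2,6-dihydroxy-4-methoxy-5-methylbenzaldehyde
Conditions: AcCl (1.3 eq), TiCl4 (3 eq), CH2Cl2, 0 °C to reflux; cold 1 M HCl
Reagents that add atoms: none
Why: Friedel–Crafts acylation (by way of O-acylation and Fries shift) at the single free ring carbon, which is ortho/para to three oxygen donors and meta to the formyl group; TiCl4 is chosen over AlCl3 to spare the methyl ether next to the new ketone.

Step 4
Reactants: 4 2,6-dihydroxy-4-methoxy-3-methylbenzaldehyde; 7 2-methylpropanoyl chloride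
Product: 8 2,6-dihydroxy-4-methoxy-3-methyl-5-(2-methylpropanoyl)benzaldehyde
Conditions: i-PrCOCl (1.3 eq), TiCl4 (3 eq), CH2Cl2, 0 °C to reflux; cold 1 M HCl
Reagents that add atoms: none
Why: Friedel–Crafts acylation as in step 3, with the same single site of attack.

Step 5
Reactants: 6 3-acetyl-2,6-dihydroxy-4-methoxy-5-methylbenzaldehyde; 9 dimethyl 3-oxopentanedioate
Product: 10 methyl 3-(6-acetyl-5-hydroxy-7-methoxy-8-methyl-2-oxo-2H-chromen-3-yl)-3-oxopropanoate
Conditions: 9 (3 eq), piperidine (0.2 eq), AcOH (0.2 eq), MeOH, 40 °C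
Reagents that add atoms: none
Why: Knoevenagel condensation of one active methylene of the keto diester with the aldehyde, then lactonisation of the arylidene ester onto the ortho hydroxyl (the 3-acylcoumarin synthesis); the excess of 9 holds back double condensation.

Step 6
Reactants: 10 methyl 3-(6-acetyl-5-hydroxy-7-methoxy-8-methyl-2-oxo-2H-chromen-3-yl)-3-oxopropanoate; 8 2,6-dihydroxy-4-methoxy-3-methyl-5-(2-methylpropanoyl)benzaldehyde
Product: 11 6-acetyl-5-hydroxy-3-{[5-hydroxy-7-methoxy-8-methyl-6-(2-methylpropanoyl)-2-oxo-2H-chromen-3-yl]carbonyl}-7-methoxy-8-methyl-2H-chromen-2-one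
Conditions: piperidine (0.3 eq), MeCN/EtOH, 70 °C
Reagents that add atoms: none
Why: A second Knoevenagel condensation and lactonisation at the remaining active methylene, the standard route to 3,3'-carbonylbiscoumarins, places the two different outer rings on the two α-carbons of the future C4 ketone.

Step 7
Reactants: 11 6-acetyl-5-hydroxy-3-{[5-hydroxy-7-methoxy-8-methyl-6-(2-methylpropanoyl)-2-oxo-2H-chromen-3-yl]carbonyl}-7-methoxy-8-methyl-2H-chromen-2-one
Product: 12 6-acetyl-5-hydroxy-3-{[5-hydroxy-7-methoxy-8-methyl-6-(2-methylpropanoyl)-2-oxo-3,4-dihydro-2H-chromen-3-yl]carbonyl}-7-methoxy-8-methyl-3,4-dihydro-2H-chromen-2-one (mixture of diastereomers and enol forms)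
Conditions: H2 (1 atm), 10% Pd/C, THF/DMF, rt
Reagents that add atoms: none
Why: Catalytic hydrogenation of the two electron-poor coumarin C3=C4 bonds (3-acylcoumarin to 3-acyl-3,4-dihydrocoumarin) creates both bridge methylenes; the chelated aryl ketones and the lactones should survive at 1 atm, and the two new C3 centres are lost again in step 10.

Step 8
Reactants: 13 (2R)-2-methylbutanoic acid
Product: 15 (3R)-3-methylpentan-2-one, via dilithium gem-diolate 14 (not isolated)
Conditions: MeLi (2.1 eq), Et2O, 0 °C to rt; inverse quench into cold 1 M HCl; careful distillation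
Reagents that add atoms: methyllithium, [Li]C
Why: Addition of methyllithium to the lithium carboxylate gives the stable gem-diolate 14, which collapses to the methyl ketone only on acidic quench, so neither over-addition nor enolisation of the α-stereocentre should occur.

Step 9
Reactants: 15 (3R)-3-methylpentan-2-one
Product: 17 tert-butyl(dimethyl){[(3R)-3-methylpent-1-en-2-yl]oxy}silane, via lithium enolate 16 (not isolated)
Conditions: LiN(i-Pr)2 (1.1 eq), THF, −78 °C, ketone added to base; t-BuMe2SiCl (1.2 eq), DMPU, −78 °C to rt; pentane/aq. NaHCO3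
Reagents that add atoms: tert-butyl(chloro)dimethylsilane, CC(C)(C)[Si](C)(C)Cl
Why: Kinetic deprotonation by the hindered amide at the methyl group, not at the tertiary α-carbon that carries the stereocentre, followed by O-silylation fixes the enol regiochemistry and leaves the (R)-centre untouched, since the enolate never meets free ketone.

Step 10
Reactants: 12 6-acetyl-5-hydroxy-3-{[5-hydroxy-7-methoxy-8-methyl-6-(2-methylpropanoyl)-2-oxo-3,4-dihydro-2H-chromen-3-yl]carbonyl}-7-methoxy-8-methyl-3,4-dihydro-2H-chromen-2-one; 17 tert-butyl(dimethyl){[(3R)-3-methylpent-1-en-2-yl]oxy}silane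
Product: 21 (2R)-1-{3-[(3-acetyl-2,6-dihydroxy-4-methoxy-5-methylphenyl)methyl]-5-{[2,6-dihydroxy-4-methoxy-3-methyl-5-(2-methylpropanoyl)phenyl]methyl}-2,4,6-trihydroxyphenyl}-2-methylbutan-1-one, via acylketene 18 (not isolated), via silyl ketal 19 (not isolated), via triketone 20 (not isolated)
Conditions: 17 (3 eq), i-Pr2NEt (0.5 eq), PhMe, 100 °C, N2, sealed; then Bu4NF (6 eq), THF, 0 °C to rt; cold 1 M HCl
Reagents that add atoms: none
Why: Proposed new method: the enolised β-keto aryl lactone of 12 should open reversibly to the acylketene 18 (E1cB loss of an acyl-activated phenoxide, the ketene pathway known for aryl acetoacetates), and 18 should be captured irreversibly by the electron-rich enol ether 17 in an inverse-demand hetero-Diels–Alder reaction, the known behaviour of acylketenes towards enol ethers, so that the C1–C2 bond forms without enolising the α-stereocentre and gives the silyl ketal 19. Fluoride then unmasks the 1,3,5-triketone 20, whose C1 methylene between two ketones is its most acidic carbon and attacks the remaining aryl lactone in a Claisen (Dieckmann-type, 6-exo-trig) closure that forms C1–C6, frees the second outer-ring phenol and becomes irreversible by enolisation to the aromatic ring B; the closest known reaction is the Claisen cyclisation of 3,5,7-triketo esters to acylphloroglucinols. Ring B is the only ring closed, and only in the Claisen mode, because an aldol closure would have to use C3 or C5, which already carry the benzyl arms and could give only quaternary aldols that cannot aromatise and revert. No stereocentre is formed: the (R)-centre comes unchanged from 13, the C3 centres of the lactones vanish on aromatisation, and the α-hydrogen of the acyl group is shielded from base by the adjacent enolate and later phenoxide charge. The step needs mono-addition and C- instead of O-acylation: once 19 has formed the central ketone is a vinylogous ester that no longer activates the second lactone for ketene formation, and O-acylated by-products are aryl esters that can return to 20 while aromatisation is the only exit. Which lactone opens first is immaterial, since C3 and C5 of ring B are exchanged by its local axis through C1 and C4.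

**Compound list**
1 | 2-methylbenzene-1,3,5-triol | Cc1c(O)cc(O)cc1O | starting material
2 | dimethyl[(2,4,6-trihydroxy-3-methylphenyl)methylidene]azanium chloride | C[N+](C)=Cc1c(O)cc(O)c(C)c1O.[Cl-] | intermediate (not isolated)
3 | 2,4,6-trihydroxy-3-methylbenzaldehyde | Cc1c(O)cc(O)c(C=O)c1O | intermediate
4 | 2,6-dihydroxy-4-methoxy-3-methylbenzaldehyde | COc1cc(O)c(C=O)c(O)c1C | intermediate
5 | acetyl chloride | CC(Cl)=O | starting material
6 | 3-acetyl-2,6-dihydroxy-4-methoxy-5-methylbenzaldehyde | CC(=O)c1c(O)c(C=O)c(O)c(C)c1OC | intermediate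
7 | 2-methylpropanoyl chloride | CC(C)C(Cl)=O | starting material
8 | 2,6-dihydroxy-4-methoxy-3-methyl-5-(2-methylpropanoyl)benzaldehyde | CC(C)C(=O)c1c(O)c(C=O)c(O)c(C)c1OC | intermediate
9 | dimethyl 3-oxopentanedioate | COC(=O)CC(=O)CC(=O)OC | starting material
10 | methyl 3-(6-acetyl-5-hydroxy-7-methoxy-8-methyl-2-oxo-2H-chromen-3-yl)-3-oxopropanoate | COC(=O)CC(=O)C1=Cc2c(O)c(C(C)=O)c(OC)c(C)c2OC1=O | intermediate
11 | 6-acetyl-5-hydroxy-3-{[5-hydroxy-7-methoxy-8-methyl-6-(2-methylpropanoyl)-2-oxo-2H-chromen-3-yl]carbonyl}-7-methoxy-8-methyl-2H-chromen-2-one | CC(=O)c1c(O)c2C=C(C(=O)C3=Cc4c(O)c(C(=O)C(C)C)c(OC)c(C)c4OC3=O)C(=O)Oc2c(C)c1OC | intermediate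
12 | 6-acetyl-5-hydroxy-3-{[5-hydroxy-7-methoxy-8-methyl-6-(2-methylpropanoyl)-2-oxo-3,4-dihydro-2H-chromen-3-yl]carbonyl}-7-methoxy-8-methyl-3,4-dihydro-2H-chromen-2-one (diastereomer mixture) | CC(=O)c1c(O)c2CC(C(=O)C3Cc4c(O)c(C(=O)C(C)C)c(OC)c(C)c4OC3=O)C(=O)Oc2c(C)c1OC | intermediate
13 | (2R)-2-methylbutanoic acid | CC[C@@H](C)C(=O)O | starting material
14 | dilithium (3R)-3-methylpentane-2,2-bis(olate) | CC[C@@H](C)C(C)([O-])[O-].[Li+].[Li+] | intermediate (not isolated)
15 | (3R)-3-methylpentan-2-one | CC[C@@H](C)C(C)=O | intermediate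
16 | lithium (3R)-3-methylpent-1-en-2-olate | CC[C@@H](C)C(=C)[O-].[Li+] | intermediate (not isolated)
17 | tert-butyl(dimethyl){[(3R)-3-methylpent-1-en-2-yl]oxy}silane | CC[C@@H](C)C(=C)O[Si](C)(C)C(C)(C)C | intermediate
18 | 2-[(3-acetyl-2,6-dihydroxy-4-methoxy-5-methylphenyl)methyl]-3-[5-hydroxy-7-methoxy-8-methyl-6-(2-methylpropanoyl)-2-oxo-3,4-dihydro-2H-chromen-3-yl]prop-1-ene-1,3-dione (acylketene) | CC(=O)c1c(O)c(CC(=C=O)C(=O)C2Cc3c(O)c(C(=O)C(C)C)c(OC)c(C)c3OC2=O)c(O)c(C)c1OC | intermediate (not isolated)
19 | 5-[(3-acetyl-2,6-dihydroxy-4-methoxy-5-methylphenyl)methyl]-2-[(2R)-butan-2-yl]-2-{[tert-butyl(dimethyl)silyl]oxy}-6-[5-hydroxy-7-methoxy-8-methyl-6-(2-methylpropanoyl)-2-oxo-3,4-dihydro-2H-chromen-3-yl]-2,3-dihydro-4H-pyran-4-one (either configuration at the ketal and lactone carbons) | CC[C@@H](C)C1(O[Si](C)(C)C(C)(C)C)CC(=O)C(Cc2c(O)c(C)c(OC)c(C(C)=O)c2O)=C(C2Cc3c(O)c(C(=O)C(C)C)c(OC)c(C)c3OC2=O)O1 | intermediate (not isolated)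
20 | (6R)-2-[(3-acetyl-2,6-dihydroxy-4-methoxy-5-methylphenyl)methyl]-1-[5-hydroxy-7-methoxy-8-methyl-6-(2-methylpropanoyl)-2-oxo-3,4-dihydro-2H-chromen-3-yl]-6-methyloctane-1,3,5-trione | CC[C@@H](C)C(=O)CC(=O)C(Cc1c(O)c(C)c(OC)c(C(C)=O)c1O)C(=O)C1Cc2c(O)c(C(=O)C(C)C)c(OC)c(C)c2OC1=O | intermediate (not isolated)
21 | (2R)-1-{3-[(3-acetyl-2,6-dihydroxy-4-methoxy-5-methylphenyl)methyl]-5-{[2,6-dihydroxy-4-methoxy-3-methyl-5-(2-methylpropanoyl)phenyl]methyl}-2,4,6-trihydroxyphenyl}-2-methylbutan-1-one | CC[C@@H](C)C(=O)c1c(O)c(Cc2c(O)c(C)c(OC)c(C(C)=O)c2O)c(O)c(Cc2c(O)c(C)c(OC)c(C(=O)C(C)C)c2O)c1O | target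

**Count.** Total steps: 10. Longest linear sequence: 7 steps (steps 1, 2, 3, 5, 6, 7, 10).

**Steps most likely to fail**

Step 10 (proposed new method). Possible failures are:
- slow release of the ketene from the lactone, or its return to the lactone;
- transfer of the silyl group from 17 to the phenols;
- acid-catalysed double-bond shift in 17 with erosion of configuration;
- loss of silanol from 19 to a 4-pyranone that resists opening;
- O- instead of C-cyclisation of 20 to a 4-hydroxypyranone.

The fallback uses known chemistry, sets out from 6, 8 and 13 and returns at 21. Acid 13 would be converted with (COCl)2 and catalytic DMF into (2R)-2-methylbutanoyl chloride F1. A Friedel–Crafts acylation of commercial phloroglucinol with F1 (AlCl3, PhNO2/CH2Cl2) would give (2R)-2-methyl-1-(2,4,6-trihydroxyphenyl)butan-1-one F2. Aldehyde 6 would be reduced with NaBH4 (THF/EtOH, 0 °C) to 1-[2,4-dihydroxy-3-(hydroxymethyl)-6-methoxy-5-methylphenyl]ethan-1-one F3. Warmed with an excess of F2 (1,4-dioxane/H2O, 80 °C), F3 would lose water to an o-quinone methide and give the mono-bridged ketone (2R)-1-{3-[(3-acetyl-2,6-dihydroxy-4-methoxy-5-methylphenyl)methyl]-2,4,6-trihydroxyphenyl}-2-methylbutan-1-one F4. The same reduction of 8 would give 1-[2,4-dihydroxy-3-(hydroxymethyl)-6-methoxy-5-methylphenyl]-2-methylpropan-1-one F5, whose quinone methide would be taken up by the last free ring carbon of F4 to give 21.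

Step 7. The donor-substituted, poorly soluble biscoumarin may be saturated incompletely, or a ketone may be reduced or hydrogenolysed. The fallback sets out from 6 and 8 and returns at 12, with the bridge methylenes made by hydride transfer before the ketone is assembled. Aldehyde 6 with Meldrum's acid and Hantzsch ester (catalytic L-proline, EtOH, rt; Knoevenagel condensation, transfer hydrogenation, lactonisation with loss of acetone) would give 6-acetyl-5-hydroxy-7-methoxy-8-methyl-2-oxo-3,4-dihydro-2H-chromene-3-carboxylic acid F6. Aldehyde 8 would give in the same way 5-hydroxy-7-methoxy-8-methyl-6-(2-methylpropanoyl)-2-oxo-3,4-dihydro-2H-chromene-3-carboxylic acid F7. F7 would be activated with carbonyldiimidazole to 5-hydroxy-3-(1H-imidazole-1-carbonyl)-7-methoxy-8-methyl-6-(2-methylpropanoyl)-3,4-dihydro-2H-chromen-2-one F8. Condensation of F8 with the magnesium enolate of F6 (MgCl2, Et3N, MeCN), a decarboxylative Claisen condensation of the malonic half ester type, would give 12.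

Step 2. A second alkylation at a chelated hydroxyl, or C-methylation of the electron-rich ring, may compete. The fallback sets out from 3 and returns at 4, replacing selective alkylation by selective dealkylation. Aldehyde 3 would be permethylated (Me2SO4, K2CO3, acetone, reflux) to 2,4,6-trimethoxy-3-methylbenzaldehyde F9. BCl3 (2.5 eq, CH2Cl2, −78 to 0 °C) would then cleave, through the boron chelate, only the two methyl ethers ortho to the formyl group and leave the para ether, giving 4.

**Further compounds**
F1 | step 10 | (2R)-2-methylbutanoyl chloride | CC[C@@H](C)C(Cl)=O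
F2 | step 10 | (2R)-2-methyl-1-(2,4,6-trihydroxyphenyl)butan-1-one | CC[C@@H](C)C(=O)c1c(O)cc(O)cc1O
F3 | step 10 | 1-[2,4-dihydroxy-3-(hydroxymethyl)-6-methoxy-5-methylphenyl]ethan-1-one | CC(=O)c1c(O)c(CO)c(O)c(C)c1OC
F4 | step 10 | (2R)-1-{3-[(3-acetyl-2,6-dihydroxy-4-methoxy-5-methylphenyl)methyl]-2,4,6-trihydroxyphenyl}-2-methylbutan-1-one | CC[C@@H](C)C(=O)c1c(O)cc(O)c(Cc2c(O)c(C)c(OC)c(C(C)=O)c2O)c1O
F5 | step 10 | 1-[2,4-dihydroxy-3-(hydroxymethyl)-6-methoxy-5-methylphenyl]-2-methylpropan-1-one | CC(C)C(=O)c1c(O)c(CO)c(O)c(C)c1OC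
F6 | step 7 | 6-acetyl-5-hydroxy-7-methoxy-8-methyl-2-oxo-3,4-dihydro-2H-chromene-3-carboxylic acid | CC(=O)c1c(O)c2CC(C(=O)O)C(=O)Oc2c(C)c1OC
F7 | step 7 | 5-hydroxy-7-methoxy-8-methyl-6-(2-methylpropanoyl)-2-oxo-3,4-dihydro-2H-chromene-3-carboxylic acid | CC(C)C(=O)c1c(O)c2CC(C(=O)O)C(=O)Oc2c(C)c1OC
F8 | step 7 | 5-hydroxy-3-(1H-imidazole-1-carbonyl)-7-methoxy-8-methyl-6-(2-methylpropanoyl)-3,4-dihydro-2H-chromen-2-one | CC(C)C(=O)c1c(O)c2CC(C(=O)n3ccnc3)C(=O)Oc2c(C)c1OC
F9 | step 2 | 2,4,6-trimethoxy-3-methylbenzaldehyde | COc1cc(OC)c(C=O)c(OC)c1C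
A1 | direct plan | (2R)-2-methyl-1-(2,4,6-trihydroxyphenyl)butan-1-one | CC[C@@H](C)C(=O)c1c(O)cc(O)cc1O
A2 | direct plan | 1-{3-[(dimethylamino)methyl]-2,4-dihydroxy-6-methoxy-5-methylphenyl}ethan-1-one | CC(=O)c1c(OC)c(C)c(O)c(CN(C)C)c1O
A3 | direct plan | 1-{3-[(dimethylamino)methyl]-2,4-dihydroxy-6-methoxy-5-methylphenyl}-2-methylpropan-1-one | CC(C)C(=O)c1c(OC)c(C)c(O)c(CN(C)C)c1O
A4 | direct plan | (2R)-1-{3-[(3-acetyl-2,6-dihydroxy-4-methoxy-5-methylphenyl)methyl]-2,4,6-trihydroxyphenyl}-2-methylbutan-1-one | CC[C@@H](C)C(=O)c1c(O)cc(O)c(Cc2c(O)c(C)c(OC)c(C(C)=O)c2O)c1O
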